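A small charge is where I look first. Cedar, with 0.075 M of free monomer, loses 8.9 percentage points of its charge between 5.00 h and 10.0 h, while birch, with 0.28 M, loses 21 points. The percentage loss climbs with the charge, as if part of the free monomer did not count.

| flask | free monomer | initiator | remark | time |
|---|---|---|---|---|
| cedar | 0.075 M | 2 mM | run made earlier |  |
| ash | 0.18 M | 2 mM | run made earlier |  |
| birch | 0.28 M | 2 mM | run made earlier |  |
| eta | 0.10 M | 2.0 mM |  | 20 h |
| zeta | 0.30 M | 2.0 mM |  | 20 h |

| run | time / h | monomer in chains / % | free monomer / % |
|---|---|---|---|
| cedar | 0.833 | 1.1 | 98.4 |
| cedar | 2.50 | 4.9 | 94.7 |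
| cedar | 5.00 | 11.3 | 89.1 |
| cedar | 8.00 | 16.8 | 83.8 |
| cedar | 10.0 | 19.7 | 80.2 |
| ash | 0.833 | 2.5 | 97.2 |
| ash | 2.50 | 12.9 | 87.9 |
| ash | 5.00 | 25.4 | 73.7 |
| ash | 8.00 | 38.8 | 61.8 |
| ash | 10.0 | 44.7 | 55.3 |
| birch | 0.833 | 4.3 | 95.8 |
| birch | 2.50 | 15.4 | 84.3 |
| birch | 5.00 | 31.0 | 68.8 |
| birch | 8.00 | 44.8 | 55.0 |
| birch | 10.0 | 52.1 | 47.7 |

(each reading ± 0.3 percentage points)

- the average divides the monomer in chains by the number of chains begun, living and dead together
- the analysis behind the earlier runs scatters by 0.3 percentage points, standard deviation
- steps thought possible: monomer in chains + living end -> free monomer + living end; initiator -> spent initiator B; free monomer + living end -> monomer in chains + living end; 2 initiator -> spent initiator A; free monomer + initiator -> living end + monomer in chains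
- the earlier runs do not show the number of chains; that part of a forecast is a guess

1. which of the two ends with the longer chains by the average number of monomer units in a chain (chains begun, living or dead) ("neither" if they lie within 10 %) (eta / zeta / neither)
2. average number of monomer units in a chain (chains begun, living or dead) at the end, eta
3. average number of monomer units in a chain (chains begun, living or dead) at the end, zeta

The average needs monomer consumed and chains begun, and the readings speak to the first. My first way runs across flasks. Over that window I set net loss in M/h against mean [free monomer] for cedar and birch. The line has slope 0.105 h⁻¹ and reaches zero at 0.0508 M. That intercept is the floor, the [free monomer] at which addition to a living end and release from it balance: the equilibrium monomer concentration.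

My second way stays within birch and compares its early and late windows, giving slope 0.101 h⁻¹ and floor 0.0428 M. The slopes stand close, though the two ways share birch readings, and the floors part by 0.00800 M. The scatter carries the second floor by about 0.0108 M, which is more than that gap. So the gap lies within the scatter of the second way, and I keep the first floor.

In logarithms, I take ln([free monomer] − floor) to fall straight, one power of ten per 21.9 h. The 20 h asked is less than that, so I reckon that 87.8 % of the excess goes. That consumes 0.0432 M in eta and 0.219 M in zeta. Counting each initiator of the 2.0 mM as one chain, I get 21.6 and 110.

The forecast says zeta, with 34 for eta and 130 for zeta, on 1.25 mM and 1.67 mM of chains, where I take the full charge. In its words: “Chain count is an extrapolated guess.”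

The flask gives zeta, with 24.4 for eta and 114 for zeta.

    monomer in chains + living end → free monomer + living end, rate k1*[living end] as long as [monomer in chains] is above zero (k = 7.30 × 10⁻⁴ s⁻¹)
    initiator → spent initiator B (k = 7.00 × 10⁻⁶ s⁻¹)
    free monomer + living end → monomer in chains + living end, rate k3*[living end]*[free monomer] (k = 0.0150 M⁻¹ s⁻¹)
    2 initiator → spent initiator A (k = 0.00930 M⁻¹ s⁻¹)
    free monomer + initiator → living end + monomer in chains (k = 0.00190 M⁻¹ s⁻¹)

Eta and zeta part through their charge of free monomer: with that difference taken away, zeta's charge cut to eta's, its average falls from 114 to 24.4. Eta's monomer in chains stands at 0.0429 M against the forecast's 0.042 M consumed, but its living end stands at 0.00176 M against the forecast's 1.25 mM of chains.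

For a neighbour flask, zeta with its free monomer cut to 0.12 M, the floor gives 49.4 % of the free monomer left and an average of 30.4. The simulation of that neighbour gives 49.9 % left and an average of 33.5.

The numbers in the tables are calculated with made-up constants; the scatter is artificial.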